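**Retrosynthetic overview**

- The 2H-pyran ring is disconnected last, at its aryl–CH= bond and its O–C(CH3)2 bond. This leads back to a CH2-bridged two-ring precursor plus prenal, joined by a formal [3+3] annulation (Knoevenagel condensation, then oxa-6π electrocyclisation).
- The CH2 bridge comes from the C-6 methyl group of the dienone ring, which is dehydrogenated to an α-methylene trione and captured by an aromatic C–H of the butyrophenone ring.
- The quaternary stereocentre comes from a desymmetrising, dearomative Pd-catalysed geranylation of the symmetric 2,4,6-trihydroxy-3,5-dimethylacetophenone.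
- Ring order: both carbocycles are bought as benzene rings (one is dearomatised in step 1, none is built). The pyran is the only ring that is closed, and it is closed after the rest of the skeleton is complete.
- Enabling feature: in the bridged precursor the butyrophenone ring has one unsubstituted carbon, C-5. It lies between the free O-6–H (ortho to the butyryl-bearing carbon) and the silyl-blocked O-4. All six carbons of the dienone ring are substituted (C-4 quaternary). The annulation therefore has one carbon site and one oxygen available.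

Key step: step 4

Assumption: descriptors refer to the enol tautomer drawn in the SMILES; which enantiomer of the Trost ligand gives the R centre must be found by experiment. "Geranyl" means (2E)-3,7-dimethylocta-2,6-dien-1-yl.

**Step 1**
Reactants: 1 2,4,6-trihydroxy-3,5-dimethylacetophenone; 2 geranyl acetate
Product: 3 (4R)-2-acetyl-4-geranyl-3,5-dihydroxy-4,6-dimethylcyclohexa-2,5-dien-1-one
Conditions: Pd2(dba)3·CHCl3 (2.5 mol%), DACH-phenyl Trost ligand (7.5 mol%, the enantiomer that furnishes (R)-3), Et3N (2.2 equiv), 1 (1.2 equiv), degassed CH2Cl2, 0 °C → rt; aq. citric acid work-up, Pd removed on thiol silica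
Reagents that add atoms: none
Why: Proposed new method: the C2v-symmetric phenolate of 1 has only two alkylatable ring carbons, the homotopic methyl-bearing C-3 and C-5 (the third bears the acetyl group), so outer-sphere attack on the (π-geranyl)Pd–ligand cation at its unhindered terminus must dearomatise and keeps the E-linear chain, while the ligand pocket (amide N–H to phenolate contact) is asked to pick one enantiotopic face of either carbon and so set the quaternary centre as R; the closest known reaction types are the Pd-catalysed asymmetric allylic alkylation of prochiral stabilised carbon nucleophiles with geranyl and prenyl electrophiles and the racemic dearomative C-allylation of fully substituted acylphloroglucinols.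

**Step 2**
Reactants: 4 1-(2,4,6-trihydroxyphenyl)butan-1-one
Product: 5 1-[2,6-dihydroxy-4-(triisopropylsilyloxy)phenyl]butan-1-one
Conditions: TIPSCl (1.05 equiv), imidazole (2.2 equiv), DMF, 0 °C
Reagents that add atoms: triisopropylsilyl chloride, CC(C)[Si](Cl)(C(C)C)C(C)C
Why: Silyl ether formation should be selective for the para hydroxyl, which is the most acidic, unhindered and not hydrogen-bonded, whereas the two ortho hydroxyls flank the butyryl group and chelate its carbonyl.

**Step 3**
Reactants: 3 (4R)-2-acetyl-4-geranyl-3,5-dihydroxy-4,6-dimethylcyclohexa-2,5-dien-1-one; 5 1-[2,6-dihydroxy-4-(triisopropylsilyloxy)phenyl]butan-1-one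
Product: 7 1-[3-{[(3R)-5-acetyl-3-geranyl-2,4-dihydroxy-3-methyl-6-oxocyclohexa-1,4-dien-1-yl]methyl}-2,6-dihydroxy-4-(triisopropylsilyloxy)phenyl]butan-1-one, via methylene trione 6 (not isolated)
Conditions: Ag2O (0.6 equiv), TEMPO (1.1 equiv), 5 (2.0 equiv), THF, 0 °C → rt, dark; excess 5 recovered
Reagents that add atoms: none
Why: Ag2O/TEMPO dehydrogenation of the C-6 methyl group of an enolised 2-acyl-cyclohexane-1,3,5-trione to its α-methylene trione (ortho-quinone methide) has precedent on this substrate class, and 6 should be captured by Friedel–Crafts-type Michael addition of one of the two equivalent CH positions of 5, as in couplings of acylphloroglucinols with alkylidene triketones; no stereocentre is formed and the quaternary centre is not touched.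

**Step 4**
Reactants: 7 silyl-protected CH2-bridged precursor; 8 3-methylbut-2-enal (prenal)
Product: 10 1-[6-{[(3R)-5-acetyl-3-geranyl-2,4-dihydroxy-3-methyl-6-oxocyclohexa-1,4-dien-1-yl]methyl}-7-hydroxy-2,2-dimethyl-5-(triisopropylsilyloxy)-2H-chromen-8-yl]butan-1-one, via oxatriene 9 (not isolated)
Conditions: 8 (3 equiv), ethylenediammonium diacetate (20 mol%), toluene, 60 °C
Reagents that add atoms: none
Why: EDDA converts prenal into its α,β-unsaturated iminium ion, which is attacked 1,2 by C-5 of the butyrophenone ring (the only ring carbon of 7 that still carries hydrogen), and loss of the amine gives the 1-oxatriene (vinyl ortho-quinone methide) 9 with the C-6 oxygen as the dienone carbonyl. 9 closes by a thermal disrotatory oxa-6π electrocyclisation that forms the O–C(CH3)2 bond and re-aromatises the ring; the closest known reaction type is the EDDA- or pyridine-mediated formal [3+3] chromenylation of phloroglucinols and acylphloroglucinols with prenal or citral. The pyran is thus closed in a pericyclic six-electron mode after an intermolecular C–C bond formation, so one operation adds five carbons, two bonds and the last ring. No stereocentre is formed (the new sp3 carbon carries two methyl groups) and the quaternary centre of the dienone ring is not involved. The step needs site selectivity, secured because every carbon of the dienone ring is substituted and the butyrophenone ring has a single CH, and oxygen regioselectivity, secured by the silyl group on O-4, so that only O-6, the oxygen ortho to the butyryl-bearing carbon, can close. The buffered, non-basic medium and 60 °C are chosen to keep the CH2 bridge from retro-Michael scrambling and the C-geranyl dienone from sigmatropic shifts.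

**Step 5**
Reactants: 10 silyl-protected chromene
Product: 11 1-[6-{[(3R)-5-acetyl-3-geranyl-2,4-dihydroxy-3-methyl-6-oxocyclohexa-1,4-dien-1-yl]methyl}-5,7-dihydroxy-2,2-dimethyl-2H-chromen-8-yl]butan-1-one (CNP0152509.1)
Conditions: TBAF (1.2 equiv), AcOH (1.2 equiv), THF, 0 °C
Reagents that add atoms: none
Why: Buffered fluoride cleavage of the aryl silyl ether should leave the chromene, the geranyl alkenes, the enolised trione and the CH2 bridge untouched, and no stereocentre is affected.

**Compound list**

1 | 2,4,6-trihydroxy-3,5-dimethylacetophenone | CC(=O)c1c(O)c(C)c(O)c(C)c1O | starting material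
2 | geranyl acetate | CC(=O)OC/C=C(\C)CCC=C(C)C | starting material
3 | (4R)-2-acetyl-4-geranyl-3,5-dihydroxy-4,6-dimethylcyclohexa-2,5-dien-1-one | CC1=C(O)[C@@](C)(C/C=C(\C)CCC=C(C)C)C(O)=C(C(C)=O)C1=O | intermediate
4 | 1-(2,4,6-trihydroxyphenyl)butan-1-one | CCCC(=O)c1c(O)cc(O)cc1O | starting material
5 | 1-[2,6-dihydroxy-4-(triisopropylsilyloxy)phenyl]butan-1-one | CCCC(=O)c1c(O)cc(O[Si](C(C)C)(C(C)C)C(C)C)cc1O | intermediate
6 | (4S)-2-acetyl-4-geranyl-3-hydroxy-4-methyl-6-methylidenecyclohex-2-ene-1,5-dione | C=C1C(=O)[C@@](C)(C/C=C(\C)CCC=C(C)C)C(O)=C(C(C)=O)C1=O | intermediate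
7 | 1-[3-{[(3R)-5-acetyl-3-geranyl-2,4-dihydroxy-3-methyl-6-oxocyclohexa-1,4-dien-1-yl]methyl}-2,6-dihydroxy-4-(triisopropylsilyloxy)phenyl]butan-1-one | CCCC(=O)c1c(O)c(CC2=C(O)[C@@](C)(C/C=C(\C)CCC=C(C)C)C(O)=C(C(C)=O)C2=O)c(O[Si](C(C)C)(C(C)C)C(C)C)cc1O | intermediate
8 | 3-methylbut-2-enal (prenal) | CC(C)=CC=O | starting material
9 | 1-oxatriene from 7 and prenal: butyrophenone ring as 2-butanoyl-3-hydroxy-5-(triisopropylsilyloxy)-6-[(Z)-3-methylbut-2-en-1-ylidene]cyclohexa-2,4-dien-1-one, with the (3R)-dienone-ring methyl group at C-4 | CCCC(=O)C1=C(O)C(CC2=C(O)[C@@](C)(C/C=C(\C)CCC=C(C)C)C(O)=C(C(C)=O)C2=O)=C(O[Si](C(C)C)(C(C)C)C(C)C)/C(=C/C=C(C)C)C1=O | intermediate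
10 | 1-[6-{[(3R)-5-acetyl-3-geranyl-2,4-dihydroxy-3-methyl-6-oxocyclohexa-1,4-dien-1-yl]methyl}-7-hydroxy-2,2-dimethyl-5-(triisopropylsilyloxy)-2H-chromen-8-yl]butan-1-one | CCCC(=O)c1c(O)c(CC2=C(O)[C@@](C)(C/C=C(\C)CCC=C(C)C)C(O)=C(C(C)=O)C2=O)c(O[Si](C(C)C)(C(C)C)C(C)C)c2c1OC(C)(C)C=C2 | intermediate
11 | 1-[6-{[(3R)-5-acetyl-3-geranyl-2,4-dihydroxy-3-methyl-6-oxocyclohexa-1,4-dien-1-yl]methyl}-5,7-dihydroxy-2,2-dimethyl-2H-chromen-8-yl]butan-1-one | CCCC(=O)c1c(O)c(CC2=C(O)[C@@](C)(C/C=C(\C)CCC=C(C)C)C(O)=C(C(C)=O)C2=O)c(O)c2c1OC(C)(C)C=C2 | target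

**Step count**

Total steps: 5. Longest linear sequence: 4 (1 → 3 → 7 → 10 → 11); step 2 is a one-step branch.

**Steps most likely to fail**

1. Step 1 (proposed new method). The catalyst may discriminate poorly between the two enantiotopic faces of each methyl-bearing carbon. The enantiomeric purity may also erode through reversible ionisation of the new C–C bond by Pd(0), and a second geranylation or E/Z scrambling of the allyl unit may occur. The fallback sets out from 1 and comes back at 3. Base-mediated C-alkylation of 1 with geranyl bromide (NaOMe, MeOH, 0 °C), a known dearomative alkylation of fully substituted acylphloroglucinols, should give racemic 2-acetyl-4-geranyl-3,5-dihydroxy-4,6-dimethylcyclohexa-2,5-dien-1-one F1. The acidic enol is then resolved classically by crystallising the 1-phenylethylammonium salt of the R acid F2 (the amine is used as whichever enantiomer makes the salt of this acid crystallise first). Dilute HCl releases 3.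

2. Step 3. The oxidant may go on to dehydrogenate the newly formed, doubly activated CH2 bridge. The methylene trione may also oligomerise or add to a geranyl alkene before the arene captures it, and a second trione may add to the remaining CH of the arene. The fallback sets out from 3 and comes back at 7, and it separates the oxidation from the coupling. Selenenylation at C-6 (PhSeCl, pyridine, CH2Cl2, −78 °C) should give (4S)-2-acetyl-4-geranyl-3-hydroxy-4,6-dimethyl-6-(phenylselanyl)cyclohex-2-ene-1,5-dione F3. Oxidation (H2O2, CH2Cl2, 0 °C) gives the selenoxide F4, whose syn-elimination releases 6 in the presence of 5 and leads to 7.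

3. Step 4. Amine and heat may cause retro-Michael scrambling of the CH2 bridge, and condensation at the CH next to the bulky silyl ether may be slow, so that prenal self-condensation competes. The fallback sets out from 5 and comes back at 10, and it still closes the pyran last. C-Prenylation of 5 (prenyl bromide, DBU, THF, 0 °C) should give 1-[2,6-dihydroxy-3-(3-methylbut-2-en-1-yl)-4-(triisopropylsilyloxy)phenyl]butan-1-one F5. Coupling with 3 under the conditions of step 3 gives the prenylated CH2-bridged dimer F6. DDQ (1.1 equiv, benzene, rt) then abstracts the benzylic hydride of the prenyl group, and the resulting ortho-quinone methide closes onto O-6 by oxa-6π electrocyclisation to give 10.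

**Further compounds**

F1 | step 1 | racemic 2-acetyl-4-geranyl-3,5-dihydroxy-4,6-dimethylcyclohexa-2,5-dien-1-one | CC1=C(O)C(C)(C/C=C(\C)CCC=C(C)C)C(O)=C(C(C)=O)C1=O
F2 | step 1 | 1-phenylethylammonium enolate of (4R)-2-acetyl-4-geranyl-3,5-dihydroxy-4,6-dimethylcyclohexa-2,5-dien-1-one (the amine, a single enantiomer, is drawn without its configuration) | CC1=C([O-])[C@@](C)(C/C=C(\C)CCC=C(C)C)C(O)=C(C(C)=O)C1=O.CC([NH3+])c1ccccc1
F3 | step 3 | (4S)-2-acetyl-4-geranyl-3-hydroxy-4,6-dimethyl-6-(phenylselanyl)cyclohex-2-ene-1,5-dione, both C-6 epimers | CC1([Se]c2ccccc2)C(=O)[C@@](C)(C/C=C(\C)CCC=C(C)C)C(O)=C(C(C)=O)C1=O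
F4 | step 3 | selenoxide of F3, (4S)-2-acetyl-4-geranyl-3-hydroxy-4,6-dimethyl-6-(phenylseleninyl)cyclohex-2-ene-1,5-dione | CC1([Se](=O)c2ccccc2)C(=O)[C@@](C)(C/C=C(\C)CCC=C(C)C)C(O)=C(C(C)=O)C1=O
F5 | step 4 | 1-[2,6-dihydroxy-3-(3-methylbut-2-en-1-yl)-4-(triisopropylsilyloxy)phenyl]butan-1-one | CCCC(=O)c1c(O)c(CC=C(C)C)c(O[Si](C(C)C)(C(C)C)C(C)C)cc1O
F6 | step 4 | 1-[3-{[(3R)-5-acetyl-3-geranyl-2,4-dihydroxy-3-methyl-6-oxocyclohexa-1,4-dien-1-yl]methyl}-2,6-dihydroxy-5-(3-methylbut-2-en-1-yl)-4-(triisopropylsilyloxy)phenyl]butan-1-one | CCCC(=O)c1c(O)c(CC2=C(O)[C@@](C)(C/C=C(\C)CCC=C(C)C)C(O)=C(C(C)=O)C2=O)c(O[Si](C(C)C)(C(C)C)C(C)C)c(CC=C(C)C)c1O
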